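**Assumption:** (+)-gallocatechin (2R,3S), 3,4,5-tris(benzyloxy)benzoic acid and 2,4-dihydroxybenzaldehyde are bought; the lower flavan unit therefore comes from the chiral pool. The target is read as robinetinidol-(4α→6)-gallocatechin (upper unit 2R,3S,4S: 2,3-trans-3,4-trans; lower unit 2R,3S).

## Retrosynthetic overview

1. Target ⇐ one hydrogenolysis that removes eight O-benzyl groups and a C8 bromine.
2. Upper C2 and C3 ⇐ hydroboration–oxidation of a 4-aryl-4H-flav-2-ene; both centres are relayed from C4.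
3. Interflavan C4–C6 bond and the C4 stereocentre ⇐ dearomative Friedel–Crafts addition of C8-brominated, benzylated (+)-gallocatechin to C4 of a 7-hydroxyflavylium cation paired with a chiral phosphate.
4. Flavylium salt ⇐ 2,4-dihydroxybenzaldehyde + 3′,4′,5′-tris(benzyloxy)acetophenone (from the benzoic acid).
5. Ring order: the lower rings A, C and B are bought intact; the upper ring C is first built as an aromatic pyrylium on the resorcinol ring A, then dearomatised at C4, then saturated at C2/C3.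

## Route

**Step 1**
Reactants: 1 (+)-gallocatechin
Product: 2 (2R,3S)-5,7-bis(benzyloxy)-2-[3,4,5-tris(benzyloxy)phenyl]chroman-3-ol
Conditions: BnBr (5.5 equiv), K2CO3 (6 equiv), DMF, 0 → 20 °C, Ar
Reagents that add atoms: benzyl bromide (BrCc1ccccc1)
Why: Williamson etherification of the five phenols under carbonate leaves the aliphatic 3-OH free, and the mild base avoids C2 epimerisation, so both stereocentres are carried over unchanged.

**Step 2**
Reactants: 2 (2R,3S)-5,7-bis(benzyloxy)-2-[3,4,5-tris(benzyloxy)phenyl]chroman-3-ol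
Product: 3 (2R,3S)-5,7-bis(benzyloxy)-8-bromo-2-[3,4,5-tris(benzyloxy)phenyl]chroman-3-ol
Conditions: NBS (1.05 equiv), CH2Cl2, −78 → 0 °C
Reagents that add atoms: N-bromosuccinimide (O=C1CCC(=O)N1Br)
Why: electrophilic aromatic bromination of 5,7-dialkoxyflavans goes selectively to C8 of ring A, which blocks that position so that only C6 can react later; no stereocentre is touched.

**Step 3**
Reactants: 4 3,4,5-tris(benzyloxy)benzoic acid
Product: 6 1-[3,4,5-tris(benzyloxy)phenyl]ethan-1-one, via dilithium gem-diolate 5 (not isolated)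
Conditions: MeLi (2.3 equiv), THF, −78 → 0 °C; then 1 M HCl
Reagents that add atoms: methyllithium ([Li]C)
Why: addition of methyllithium to the lithium carboxylate stops at the dilithium gem-diolate, which gives the methyl ketone only on protonation (carboxylic acid to methyl ketone synthesis).

**Step 4**
Reactants: 6 1-[3,4,5-tris(benzyloxy)phenyl]ethan-1-one; 7 2,4-dihydroxybenzaldehyde
Product: 9 7-hydroxy-2-[3,4,5-tris(benzyloxy)phenyl]chromenylium tetrafluoroborate, via 2-hydroxychalcone 8 (not isolated)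
Conditions: 48% aq. HBF4 (3 equiv), AcOH, 25 °C, 24 h; precipitate with Et2O
Reagents that add atoms: tetrafluoroboric acid ([H+].F[B-](F)(F)F)
Why: acid-mediated Claisen–Schmidt aldol condensation followed by cyclodehydration of the 2-hydroxychalcone gives the aromatic benzopyrylium salt (Robinson-type flavylium synthesis), and the non-nucleophilic counter-ion spares the benzyl ethers.

**Step 5**
Reactants: 9 7-hydroxy-2-[3,4,5-tris(benzyloxy)phenyl]chromenylium tetrafluoroborate; 3 (2R,3S)-5,7-bis(benzyloxy)-8-bromo-2-[3,4,5-tris(benzyloxy)phenyl]chroman-3-ol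
Product: 11 (2R,3S)-5,7-bis(benzyloxy)-8-bromo-6-{(4S)-7-hydroxy-2-[3,4,5-tris(benzyloxy)phenyl]-4H-chromen-4-yl}-2-[3,4,5-tris(benzyloxy)phenyl]chroman-3-ol, via quinoidal base 10 (not isolated)
Conditions: Na2CO3 (powder), CH2Cl2, 20 °C, filter; then 3 (1.3 equiv), (R)-3,3′-bis(2,4,6-triisopropylphenyl)-1,1′-binaphthyl-2,2′-diyl hydrogen phosphate [(R)-TRIP, 10 mol %], 4 Å molecular sieves, toluene, 0 → 20 °C, Ar, dark; used crude
Reagents that add atoms: none
Why: Proposed new method: the phosphoric acid protonates quinoidal base 10 at O7 and so regenerates the aromatic flavylium cation as a hydrogen-bonded contact ion pair with the chiral phosphate (the only anion left once NaBF4 is filtered off), and C6 of 3 (C8 is blocked by bromine) adds to C4 of the pyrylium ring from the face left open by the 2,4,6-triisopropylphenyl groups, which breaks the aromaticity of ring C and sets C4 as S, while reversible O-adducts of the free 3-OH funnel to the C-adduct; the closest known reaction type is the chiral-phosphoric-acid-catalysed Friedel–Crafts 1,6-addition of arenes to para-quinone methides and to benzopyrylium ions made in situ, which gives 4-aryl-4H-chromenes.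

**Step 6**
Reactants: 11 (2R,3S)-5,7-bis(benzyloxy)-8-bromo-6-{(4S)-7-hydroxy-2-[3,4,5-tris(benzyloxy)phenyl]-4H-chromen-4-yl}-2-[3,4,5-tris(benzyloxy)phenyl]chroman-3-ol
Product: 13 (2R,3S,4S)-4-{(2R,3S)-5,7-bis(benzyloxy)-8-bromo-3-hydroxy-2-[3,4,5-tris(benzyloxy)phenyl]chroman-6-yl}-2-[3,4,5-tris(benzyloxy)phenyl]chroman-3,7-diol, via C3-alkylborane 12 (not isolated)
Conditions: BH3·THF (5 equiv), THF, 0 → 20 °C; then 30% H2O2, 3 M NaOH, 0 °C
Reagents that add atoms: hydrogen peroxide (OO); borane (B) leaves boron only in intermediate 12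
Why: hydroboration–oxidation of the enol ether C2=C3 puts boron on C3 and hydrogen on C2 in a syn addition from the face anti to the pseudoaxial C4 aryl group, and oxidation with retention then gives the 2,3-trans-3,4-trans (2R,3S) arrangement from the single 4S centre, as is known for flav-2-enes.

**Step 7**
Reactants: 13 (2R,3S,4S)-4-{(2R,3S)-5,7-bis(benzyloxy)-8-bromo-3-hydroxy-2-[3,4,5-tris(benzyloxy)phenyl]chroman-6-yl}-2-[3,4,5-tris(benzyloxy)phenyl]chroman-3,7-diol
Product: 14 robinetinidol-(4α→6)-gallocatechin, (2R,3S,4S)-4-[(2R,3S)-3,5,7-trihydroxy-2-(3,4,5-trihydroxyphenyl)chroman-6-yl]-2-(3,4,5-trihydroxyphenyl)chroman-3,7-diol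
Conditions: H2 (1 atm), Pd(OH)2/C (20 wt %), Et3N (2 equiv), THF/MeOH 1:1, 20 °C; filter under Ar, Sephadex LH-20
Reagents that add atoms: none
Why: catalytic hydrogenolysis cleaves the eight benzyl ethers and, with the amine present, the C8–Br bond in one operation, while the benzylic C2–O1 and interflavan bonds of flavans survive these conditions and no stereocentre is affected.

## Compound list

1 | (+)-gallocatechin, (2R,3S) | O[C@H]1Cc2c(O)cc(O)cc2O[C@@H]1c1cc(O)c(O)c(O)c1 | starting material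
2 | (2R,3S)-5,7-bis(benzyloxy)-2-[3,4,5-tris(benzyloxy)phenyl]chroman-3-ol | O[C@H]1Cc2c(OCc3ccccc3)cc(OCc3ccccc3)cc2O[C@@H]1c1cc(OCc2ccccc2)c(OCc2ccccc2)c(OCc2ccccc2)c1 | intermediate
3 | (2R,3S)-5,7-bis(benzyloxy)-8-bromo-2-[3,4,5-tris(benzyloxy)phenyl]chroman-3-ol | O[C@H]1Cc2c(OCc3ccccc3)cc(OCc3ccccc3)c(Br)c2O[C@@H]1c1cc(OCc2ccccc2)c(OCc2ccccc2)c(OCc2ccccc2)c1 | intermediate
4 | 3,4,5-tris(benzyloxy)benzoic acid | OC(=O)c1cc(OCc2ccccc2)c(OCc2ccccc2)c(OCc2ccccc2)c1 | starting material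
5 | dilithium 1-[3,4,5-tris(benzyloxy)phenyl]ethane-1,1-diolate (not isolated) | [Li+].[Li+].CC([O-])([O-])c1cc(OCc2ccccc2)c(OCc2ccccc2)c(OCc2ccccc2)c1 | intermediate
6 | 1-[3,4,5-tris(benzyloxy)phenyl]ethan-1-one | CC(=O)c1cc(OCc2ccccc2)c(OCc2ccccc2)c(OCc2ccccc2)c1 | intermediate
7 | 2,4-dihydroxybenzaldehyde | O=Cc1ccc(O)cc1O | starting material
8 | (E)-3-(2,4-dihydroxyphenyl)-1-[3,4,5-tris(benzyloxy)phenyl]prop-2-en-1-one (2-hydroxychalcone, not isolated) | O=C(/C=C/c1ccc(O)cc1O)c1cc(OCc2ccccc2)c(OCc2ccccc2)c(OCc2ccccc2)c1 | intermediate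
9 | 7-hydroxy-2-[3,4,5-tris(benzyloxy)phenyl]chromenylium tetrafluoroborate | Oc1ccc2ccc(-c3cc(OCc4ccccc4)c(OCc4ccccc4)c(OCc4ccccc4)c3)[o+]c2c1.F[B-](F)(F)F | intermediate
10 | 2-[3,4,5-tris(benzyloxy)phenyl]-7H-chromen-7-one (quinoidal base, not isolated) | O=C1C=CC2=CC=C(c3cc(OCc4ccccc4)c(OCc4ccccc4)c(OCc4ccccc4)c3)OC2=C1 | intermediate
11 | (2R,3S)-5,7-bis(benzyloxy)-8-bromo-6-{(4S)-7-hydroxy-2-[3,4,5-tris(benzyloxy)phenyl]-4H-chromen-4-yl}-2-[3,4,5-tris(benzyloxy)phenyl]chroman-3-ol | Oc1ccc2c(c1)OC(c1cc(OCc3ccccc3)c(OCc3ccccc3)c(OCc3ccccc3)c1)=C[C@@H]2c1c(OCc3ccccc3)c(Br)c2c(c1OCc1ccccc1)C[C@H](O)[C@@H](c1cc(OCc3ccccc3)c(OCc3ccccc3)c(OCc3ccccc3)c1)O2 | intermediate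
12 | C3-alkylborane of 11, drawn in its simplest monomeric form with the two OH groups as O-BH2 (not isolated) | BOc1ccc2c(c1)O[C@H](c1cc(OCc3ccccc3)c(OCc3ccccc3)c(OCc3ccccc3)c1)[C@@H](B)[C@@H]2c1c(OCc3ccccc3)c(Br)c2c(c1OCc1ccccc1)C[C@H](OB)[C@@H](c1cc(OCc3ccccc3)c(OCc3ccccc3)c(OCc3ccccc3)c1)O2 | intermediate
13 | (2R,3S,4S)-4-{(2R,3S)-5,7-bis(benzyloxy)-8-bromo-3-hydroxy-2-[3,4,5-tris(benzyloxy)phenyl]chroman-6-yl}-2-[3,4,5-tris(benzyloxy)phenyl]chroman-3,7-diol | Oc1ccc2c(c1)O[C@H](c1cc(OCc3ccccc3)c(OCc3ccccc3)c(OCc3ccccc3)c1)[C@@H](O)[C@@H]2c1c(OCc3ccccc3)c(Br)c2c(c1OCc1ccccc1)C[C@H](O)[C@@H](c1cc(OCc3ccccc3)c(OCc3ccccc3)c(OCc3ccccc3)c1)O2 | intermediate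
14 | robinetinidol-(4α→6)-gallocatechin (CNP0311915.1) | Oc1ccc2c(c1)O[C@H](c1cc(O)c(O)c(O)c1)[C@@H](O)[C@@H]2c1c(O)cc2c(c1O)C[C@H](O)[C@@H](c1cc(O)c(O)c(O)c1)O2 | target

## Step count

Total: 7 steps. Longest linear sequence: 5 steps (steps 1, 2, 5, 6, 7, or steps 3, 4, 5, 6, 7).

## Steps most likely to fail, with fallbacks

**Step 5 (key step).** The facial control by the chiral phosphate is unproven, and the sense of induction has to be found by experiment. The hindered C6 of 3 may also react slowly, and the flavene 11 can be oxidised by unreacted flavylium. If catalyst control fails, it is given up in favour of separation on the enantiopure lower unit. The fallback sets out from 9 and 3: quinoidal base 10 is joined to 3 with achiral diphenyl phosphate (10 mol %) in CH2Cl2, which gives 11 together with its C4 epimer, the (4R)-flavene F1, in about equal amounts. The mixture is hydroborated exactly as in step 6, which turns F1 into the diastereomer with a (2S,3R,4R) upper unit F2. Because the lower unit is a single enantiomer, 13 and F2 are diastereomers and are separated by chromatography. The route is rejoined at 13.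

**Step 6.** Borane may add with poor facial selectivity, or the C3 borane, which lies anti to the aryloxy C2–O1 bond, may eliminate with ring opening during the basic oxidation. The fallback sets out from 11: dihydroxylation of the enol ether with OsO4 (5 mol %) and N-methylmorpholine N-oxide, from the face anti to the C4 aryl group, gives the 2,3-cis-diol hemiketal F3. Ionic hydrogenation (Et3SiH, BF3·OEt2, CH2Cl2, −78 °C) then ionises C2 to the oxocarbenium ion and delivers hydride anti to the C4 aryl group, cis to the 3-OH, which puts the C2 aryl trans to the 3-OH. This comes back to the route at 13.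

**Step 4.** The acid-mediated aldol of the electron-rich aldehyde may be slow, and long exposure to strong acid can cost benzyl ethers. The fallback sets out from 6: Claisen formylation (ethyl formate, NaH, THF; HCl work-up) gives 3-oxo-3-[3,4,5-tris(benzyloxy)phenyl]propanal F4. A Bülow condensation of F4 with resorcinol (aq. HBF4, AcOH, 20 °C, short reaction time) alkylates C4 of resorcinol with the aldehyde carbon and cyclodehydrates onto the ketone. This comes back to the route at 9.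

## Further compounds

F1 | step 5 | (2R,3S)-5,7-bis(benzyloxy)-8-bromo-6-{(4R)-7-hydroxy-2-[3,4,5-tris(benzyloxy)phenyl]-4H-chromen-4-yl}-2-[3,4,5-tris(benzyloxy)phenyl]chroman-3-ol (C4 epimer of 11) | Oc1ccc2c(c1)OC(c1cc(OCc3ccccc3)c(OCc3ccccc3)c(OCc3ccccc3)c1)=C[C@H]2c1c(OCc3ccccc3)c(Br)c2c(c1OCc1ccccc1)C[C@H](O)[C@@H](c1cc(OCc3ccccc3)c(OCc3ccccc3)c(OCc3ccccc3)c1)O2
F2 | step 5 | (2S,3R,4R)-4-{(2R,3S)-5,7-bis(benzyloxy)-8-bromo-3-hydroxy-2-[3,4,5-tris(benzyloxy)phenyl]chroman-6-yl}-2-[3,4,5-tris(benzyloxy)phenyl]chroman-3,7-diol (diastereomer of 13) | Oc1ccc2c(c1)O[C@@H](c1cc(OCc3ccccc3)c(OCc3ccccc3)c(OCc3ccccc3)c1)[C@H](O)[C@H]2c1c(OCc3ccccc3)c(Br)c2c(c1OCc1ccccc1)C[C@H](O)[C@@H](c1cc(OCc3ccccc3)c(OCc3ccccc3)c(OCc3ccccc3)c1)O2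
F3 | step 6 | (2R,3S,4S)-4-{(2R,3S)-5,7-bis(benzyloxy)-8-bromo-3-hydroxy-2-[3,4,5-tris(benzyloxy)phenyl]chroman-6-yl}-2-[3,4,5-tris(benzyloxy)phenyl]chroman-2,3,7-triol (2,3-cis-diol hemiketal) | Oc1ccc2c(c1)O[C@](O)(c1cc(OCc3ccccc3)c(OCc3ccccc3)c(OCc3ccccc3)c1)[C@@H](O)[C@@H]2c1c(OCc3ccccc3)c(Br)c2c(c1OCc1ccccc1)C[C@H](O)[C@@H](c1cc(OCc3ccccc3)c(OCc3ccccc3)c(OCc3ccccc3)c1)O2
F4 | step 4 | 3-oxo-3-[3,4,5-tris(benzyloxy)phenyl]propanal | O=CCC(=O)c1cc(OCc2ccccc2)c(OCc2ccccc2)c(OCc2ccccc2)c1
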